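**Retrosynthetic overview**

1. Locants: ring A is the formyl/enal-bearing benzene with oxygens O3', O4', O5' (O4' para to the side chain), ring B the dioxane, ring C the trimethoxyphenyl; C7 is the benzylic carbon on ring C, C8 the carbon bearing CH2OH, C9 that CH2. The E-enal is cut back to the ring-A benzaldehyde (Wittig two-carbon homologation, last step).
2. Ring B is opened at O4'–C8: the O4' phenoxide opens a C8–C9 oxirane (6-exo-tet, inversion at C8). The oxirane is made in the same flask from a C8-hydroxy/C9-tosylate, and the phenols are unmasked in the same flask from allyl ethers.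
3. The C7–O3' ether comes from phenoxide opening (inversion at C7) of the (2R,3R)-glycidol obtained by Sharpless epoxidation of the E-cinnamyl alcohol. One epoxidation thus sets both stereocentres; the two inversions amount to syn addition of O3'/O4' across the E-alkene, which gives the trans ring.
4. The ring-A piece comes from 3,4,5-trihydroxybenzaldehyde: two allyl groups leave one meta hydroxyl free, and symmetry makes the two meta hydroxyls equivalent.
5. Enabling feature: the ortho C3'–O/C4'–O pair of ring A facing the vicinally oxygenated C8–C9 unit. Once O3' sits on C7, O4' is five bonds from C8, and the C9 oxygen serves as the leaving group (as an oxirane) and ends as the hydroxymethyl. Ring B is the only ring built, last, after the transient oxirane.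

Key step: step 6

Assumption: the target is read as the trans-(7S,8S) benzodioxane, and compounds 1 and 4 are taken as catalogue chemicals.

**Step 1**
Reactants: 1 methyl (2E)-3-(3,4,5-trimethoxyphenyl)prop-2-enoate
Product: 2 (2E)-3-(3,4,5-trimethoxyphenyl)prop-2-en-1-ol
Conditions: i-Bu2AlH (2.5 equiv), CH2Cl2, −78 → 0 °C; aq. potassium sodium tartrate work-up
Reagents that add atoms: none
Why: Ester reduction with i-Bu2AlH at low temperature is a 1,2-hydride reduction that leaves the conjugated E-alkene untouched, and no stereocentre is formed.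

**Step 2**
Reactants: 2 (2E)-3-(3,4,5-trimethoxyphenyl)prop-2-en-1-ol
Product: 3 [(2R,3R)-3-(3,4,5-trimethoxyphenyl)oxiran-2-yl]methanol
Conditions: Ti(OiPr)4 (10 mol%), D-(−)-diisopropyl tartrate (14 mol%), t-BuOOH (2 equiv, anhydrous in decane), 4 Å molecular sieves, CH2Cl2, −20 °C; cold NaOH/brine work-up (no acid)
Reagents that add atoms: tert-butyl hydroperoxide CC(C)(C)OO
Why: Sharpless asymmetric epoxidation, in which the tetravalent titanium–tartrate complex binds the allylic alcohol and delivers the peroxide oxygen to one alkene face, D-(−)-diisopropyl tartrate giving the (2R,3R)-epoxide of an E-cinnamyl alcohol, so that C7 and C8 are both set here by the reagent.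

**Step 3**
Reactants: 4 3,4,5-trihydroxybenzaldehyde
Product: 5 3-hydroxy-4,5-bis(prop-2-en-1-yloxy)benzaldehyde
Conditions: allyl bromide (2.1 equiv), K2CO3 (2.2 equiv), degassed DMF, 0 °C → rt, Ar; chromatographic removal of mono- and tri-ethers
Reagents that add atoms: allyl bromide C=CCBr
Why: Williamson ether synthesis under carbonate control, in which the 4-hydroxyl (para to the formyl group, the most acidic) is alkylated first and the second allyl group then enters one of the two symmetry-equivalent flanking hydroxyls, leaving a single free phenol and forming no stereocentre.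

**Step 4**
Reactants: 3 [(2R,3R)-3-(3,4,5-trimethoxyphenyl)oxiran-2-yl]methanol; 5 3-hydroxy-4,5-bis(prop-2-en-1-yloxy)benzaldehyde
Product: 6 3-{[(1S,2R)-2,3-dihydroxy-1-(3,4,5-trimethoxyphenyl)propyl]oxy}-4,5-bis(prop-2-en-1-yloxy)benzaldehyde
Conditions: 5 (1.5 equiv), NaOH (1.4 equiv), degassed H2O/1,4-dioxane, 70 °C, Ar; neutralise, recover excess 5
Reagents that add atoms: none
Why: SN2 opening of the trans-3-arylglycidol by the 2-alkoxyphenoxide at the benzylic carbon C7 in aqueous base, a well-precedented regiochemistry for 3-arylglycidols, should proceed with inversion so that C7 becomes S while C8 keeps its configuration (R), giving the erythro diol.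

**Step 5**
Reactants: 6 3-{[(1S,2R)-2,3-dihydroxy-1-(3,4,5-trimethoxyphenyl)propyl]oxy}-4,5-bis(prop-2-en-1-yloxy)benzaldehyde
Product: 7 (2R,3S)-3-[5-formyl-2,3-bis(prop-2-en-1-yloxy)phenoxy]-2-hydroxy-3-(3,4,5-trimethoxyphenyl)propyl 4-methylbenzenesulfonate
Conditions: TsCl (1.1 equiv), Et3N (1.5 equiv), Bu2SnO (5 mol%), CH2Cl2, 0 °C → rt
Reagents that add atoms: 4-methylbenzenesulfonyl chloride Cc1ccc(cc1)S(=O)(=O)Cl
Why: Regioselective monosulfonylation of a terminal 1,2-diol through its catalytic dibutylstannylene acetal should place the tosyl group on the primary C9 hydroxyl without touching a stereocentre.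

**Step 6**
Reactants: 7 (2R,3S)-3-[5-formyl-2,3-bis(prop-2-en-1-yloxy)phenoxy]-2-hydroxy-3-(3,4,5-trimethoxyphenyl)propyl 4-methylbenzenesulfonate
Product: 10 (2S,3S)-8-hydroxy-2-(hydroxymethyl)-3-(3,4,5-trimethoxyphenyl)-2,3-dihydro-1,4-benzodioxine-6-carbaldehyde, via bis-allyl oxirane 8 (not isolated), via catechol oxirane 9 (not isolated)
Conditions: K2CO3 (4 equiv), degassed MeOH, rt, 1 h; then Pd(PPh3)4 (5 mol%), rt → 45 °C, Ar, high dilution; aq. NH4Cl work-up
Reagents that add atoms: none
Why: Carbonate in methanol turns the C8 alkoxide of the hydroxy tosylate into the C8–C9 oxirane 8 with the C8–O bond untouched, zerovalent palladium then ionises both aryl allyl ethers (π-allyl palladium, allyl passed on to methanol) to give 9, and the freed O4' phenoxide attacks C8 of the oxirane from the rear while the oxirane oxygen leaves as the C9 alkoxide that becomes the hydroxymethyl group. The closest known reaction types are the base-mediated cyclisation of 2-(oxiranylmethoxy)phenols to 2-hydroxymethyl-1,4-benzodioxanes, the hydroxy sulfonate to oxirane closure, and the Pd(PPh3)4/K2CO3/MeOH cleavage of aryl allyl ethers. The transient oxirane closes in 3-exo-tet mode and ring B closes in 6-exo-tet mode, with release of oxirane strain driving the key O4'–C8 bond under mild conditions that the formyl group tolerates. C8 is set by stereospecific SN2 inversion of the (R)-oxirane carbon, which gives 8S, trans to the 7S aryl group fixed in step 4. The step needs attack at C8 (six-membered closure) instead of at the CH2 terminus (seven-membered closure) and O4' instead of O5'. This is secured because O4' is the only phenoxide ortho to the O3'–C7 tether while O5' would have to bridge meta positions, because the exo trajectory at C8 is reached through a six-membered transition state, and because the tosylate is already consumed as the oxirane before any phenoxide is unmasked, so direct displacement at C9 cannot compete.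

**Step 7**
Reactants: 10 (2S,3S)-8-hydroxy-2-(hydroxymethyl)-3-(3,4,5-trimethoxyphenyl)-2,3-dihydro-1,4-benzodioxine-6-carbaldehyde
Product: 11 (2E)-3-[(2S,3S)-8-hydroxy-2-(hydroxymethyl)-3-(3,4,5-trimethoxyphenyl)-2,3-dihydro-1,4-benzodioxin-6-yl]prop-2-enal
Conditions: Ph3P=CHCHO (1.3 equiv), toluene, 80 °C
Reagents that add atoms: (triphenylphosphoranylidene)acetaldehyde O=CC=P(c1ccccc1)(c1ccccc1)c1ccccc1
Why: Wittig olefination with the carbonyl-stabilised formylmethylene ylide should give the E-enal selectively and react faster with the aryl aldehyde than with the conjugated product, while the free phenol and primary alcohol are tolerated and the C7/C8 centres cannot epimerise under these neutral conditions.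

**Compound list**

1 | methyl (2E)-3-(3,4,5-trimethoxyphenyl)prop-2-enoate | COC(=O)/C=C/c1cc(OC)c(OC)c(OC)c1 | starting material
2 | (2E)-3-(3,4,5-trimethoxyphenyl)prop-2-en-1-ol | OC/C=C/c1cc(OC)c(OC)c(OC)c1 | intermediate
3 | [(2R,3R)-3-(3,4,5-trimethoxyphenyl)oxiran-2-yl]methanol | OC[C@H]1O[C@@H]1c1cc(OC)c(OC)c(OC)c1 | intermediate
4 | 3,4,5-trihydroxybenzaldehyde | O=Cc1cc(O)c(O)c(O)c1 | starting material
5 | 3-hydroxy-4,5-bis(prop-2-en-1-yloxy)benzaldehyde | O=Cc1cc(O)c(OCC=C)c(OCC=C)c1 | intermediate
6 | 3-{[(1S,2R)-2,3-dihydroxy-1-(3,4,5-trimethoxyphenyl)propyl]oxy}-4,5-bis(prop-2-en-1-yloxy)benzaldehyde | COc1cc([C@H](Oc2cc(C=O)cc(OCC=C)c2OCC=C)[C@H](O)CO)cc(OC)c1OC | intermediate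
7 | (2R,3S)-3-[5-formyl-2,3-bis(prop-2-en-1-yloxy)phenoxy]-2-hydroxy-3-(3,4,5-trimethoxyphenyl)propyl 4-methylbenzenesulfonate | COc1cc([C@H](Oc2cc(C=O)cc(OCC=C)c2OCC=C)[C@H](O)COS(=O)(=O)c2ccc(C)cc2)cc(OC)c1OC | intermediate
8 | 3-{(S)-[(2R)-oxiran-2-yl](3,4,5-trimethoxyphenyl)methoxy}-4,5-bis(prop-2-en-1-yloxy)benzaldehyde (bis-allyl oxirane, not isolated) | COc1cc([C@H](Oc2cc(C=O)cc(OCC=C)c2OCC=C)[C@H]2CO2)cc(OC)c1OC | intermediate
9 | 3,4-dihydroxy-5-{(S)-[(2R)-oxiran-2-yl](3,4,5-trimethoxyphenyl)methoxy}benzaldehyde (catechol oxirane, not isolated) | COc1cc([C@H](Oc2cc(C=O)cc(O)c2O)[C@H]2CO2)cc(OC)c1OC | intermediate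
10 | (2S,3S)-8-hydroxy-2-(hydroxymethyl)-3-(3,4,5-trimethoxyphenyl)-2,3-dihydro-1,4-benzodioxine-6-carbaldehyde | COc1cc([C@@H]2Oc3cc(C=O)cc(O)c3O[C@H]2CO)cc(OC)c1OC | intermediate
11 | (2E)-3-[(2S,3S)-8-hydroxy-2-(hydroxymethyl)-3-(3,4,5-trimethoxyphenyl)-2,3-dihydro-1,4-benzodioxin-6-yl]prop-2-enal | COc1cc([C@@H]2Oc3cc(/C=C/C=O)cc(O)c3O[C@H]2CO)cc(OC)c1OC | target

Total step count: 7. Longest linear sequence: 6 steps (1 → 2 → 3 → 6 → 7 → 10 → 11).

**Steps most likely to fail**

Step 6. What may go wrong is endo attack of the phenoxide at the CH2 terminus of the oxirane (seven-membered closure), solvolysis of the oxirane by methanol, or air oxidation of the catecholate before it cyclises. The fallback sets out from 6 and returns at 10 without any oxirane. Silylation of the primary hydroxyl (TBDPSCl, imidazole, DMF) should give the C9 tert-butyldiphenylsilyl ether F1. Mesylation of the C8 hydroxyl (MsCl, Et3N, CH2Cl2, 0 °C) should give the methanesulfonate F2. Deallylation with Pd(PPh3)4/K2CO3/MeOH followed by warming should give the catechol methanesulfonate F3 (not isolated), whose O4' phenoxide displaces the secondary mesylate in a 6-exo-tet SN2 reaction with the same inversion at C8, giving the silyl-protected benzodioxane aldehyde F4. Tetrabutylammonium fluoride in THF then frees 10. Because C9 is no longer electrophilic, only the six-membered closure is open.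

Step 4. What may go wrong is competition of hydroxide with the phenoxide at C7, or base-induced epoxide migration (Payne rearrangement) followed by attack at C9, which would scramble the connectivity. The fallback sets out from 3 and returns at 6. Silylation (TBSCl, imidazole, CH2Cl2) should give the glycidyl tert-butyldimethylsilyl ether F5, which has no free hydroxyl and cannot migrate. Opening with 5 and Cs2CO3 in anhydrous DMF at 80 °C, with no hydroxide present, should give the silylated aryloxy alcohol F6 by the same inversion at C7. Tetrabutylammonium fluoride then gives 6.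

Step 7. What may go wrong is over-homologation of the product enal by a second ylide equivalent, or sluggish olefination of the electron-rich aldehyde. The fallback sets out from 10 and returns at 11 through the ester oxidation level. Wittig reaction with Ph3P=CHCO2Et (toluene, 80 °C) should give the E-cinnamate ester F7, which cannot react further. Reduction with excess i-Bu2AlH (CH2Cl2, −78 °C) should give the allylic alcohol F8. MnO2 in CH2Cl2 should then oxidise only the allylic hydroxyl, not the saturated CH2OH, to give 11.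

**Further compounds**

F1 | step 6 | 3-{[(1S,2R)-3-{[tert-butyl(diphenyl)silyl]oxy}-2-hydroxy-1-(3,4,5-trimethoxyphenyl)propyl]oxy}-4,5-bis(prop-2-en-1-yloxy)benzaldehyde | COc1cc([C@H](Oc2cc(C=O)cc(OCC=C)c2OCC=C)[C@H](O)CO[Si](c2ccccc2)(c2ccccc2)C(C)(C)C)cc(OC)c1OC
F2 | step 6 | (1S,2R)-3-{[tert-butyl(diphenyl)silyl]oxy}-1-[5-formyl-2,3-bis(prop-2-en-1-yloxy)phenoxy]-1-(3,4,5-trimethoxyphenyl)propan-2-yl methanesulfonate | COc1cc([C@H](Oc2cc(C=O)cc(OCC=C)c2OCC=C)[C@H](OS(C)(=O)=O)CO[Si](c2ccccc2)(c2ccccc2)C(C)(C)C)cc(OC)c1OC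
F3 | step 6 | (1S,2R)-3-{[tert-butyl(diphenyl)silyl]oxy}-1-(5-formyl-2,3-dihydroxyphenoxy)-1-(3,4,5-trimethoxyphenyl)propan-2-yl methanesulfonate | COc1cc([C@H](Oc2cc(C=O)cc(O)c2O)[C@H](OS(C)(=O)=O)CO[Si](c2ccccc2)(c2ccccc2)C(C)(C)C)cc(OC)c1OC
F4 | step 6 | (2S,3S)-2-({[tert-butyl(diphenyl)silyl]oxy}methyl)-8-hydroxy-3-(3,4,5-trimethoxyphenyl)-2,3-dihydro-1,4-benzodioxine-6-carbaldehyde | COc1cc([C@@H]2Oc3cc(C=O)cc(O)c3O[C@H]2CO[Si](c2ccccc2)(c2ccccc2)C(C)(C)C)cc(OC)c1OC
F5 | step 4 | tert-butyl(dimethyl){[(2R,3R)-3-(3,4,5-trimethoxyphenyl)oxiran-2-yl]methoxy}silane | CC(C)(C)[Si](C)(C)OC[C@H]1O[C@@H]1c1cc(OC)c(OC)c(OC)c1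
F6 | step 4 | 3-{[(1S,2R)-3-{[tert-butyl(dimethyl)silyl]oxy}-2-hydroxy-1-(3,4,5-trimethoxyphenyl)propyl]oxy}-4,5-bis(prop-2-en-1-yloxy)benzaldehyde | COc1cc([C@H](Oc2cc(C=O)cc(OCC=C)c2OCC=C)[C@H](O)CO[Si](C)(C)C(C)(C)C)cc(OC)c1OC
F7 | step 7 | ethyl (2E)-3-[(2S,3S)-8-hydroxy-2-(hydroxymethyl)-3-(3,4,5-trimethoxyphenyl)-2,3-dihydro-1,4-benzodioxin-6-yl]prop-2-enoate | COc1cc([C@@H]2Oc3cc(/C=C/C(=O)OCC)cc(O)c3O[C@H]2CO)cc(OC)c1OC
F8 | step 7 | (2E)-3-[(2S,3S)-8-hydroxy-2-(hydroxymethyl)-3-(3,4,5-trimethoxyphenyl)-2,3-dihydro-1,4-benzodioxin-6-yl]prop-2-en-1-ol | COc1cc([C@@H]2Oc3cc(/C=C/CO)cc(O)c3O[C@H]2CO)cc(OC)c1OC
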